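## Retrosynthetic overview

1. Target 35 ⇐ macrocyclic lactone 30 by end-game group changes only: C8‑OPMB → methacrylate, C9‑OTBS → acetate, C14‑OTBDPS → CHO.
2. 30 ⇐ open-chain bromo-enoate/enal 27: an intramolecular Cr(II) Barbier allylation forms C6–C7 (10-membered carbocycle first), then O6–C12 lactonisation closes the γ-lactone (second ring).
3. 27 ⇐ aldehyde 23 by Baylis–Hillman homologation at C7 (adds C11–C13) and SN2′ bromination; 23 ⇐ alcohol 20.
4. 20 ⇐ C9–C10 disconnection: chelation-controlled addition of the vinylmetal from (Z)-iodide 17 (C1–C6, C10, C14, C15; from prenol) to aldehyde 7 (C7–C9).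
5. 7 ⇐ prochiral 2‑O‑PMB‑glycerol 3 by lipase desymmetrisation, which sets C8; C9, C7 and C6 are relayed from it.

Assumption: the lipase acetylates 2‑O‑PMB‑glycerol with the same pro‑S sense and selectivity that is documented for 2‑O‑benzylglycerol.

Numbering and abbreviations: germacrane numbering of the target is used for the chain and ring (ring C1–C10; C11 on C7 carries C12 carboxyl and C13 methylene; C14 on C10; C15 on C4). The target is 6R,7S,8S,9S, with C4=C5 E and C2/C9 cis across C1=C10. PMB = 4‑methoxybenzyl, TES = triethylsilyl, TBS = tert‑butyldimethylsilyl, TBDPS = tert‑butyldiphenylsilyl.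

## Route

### Fragment C7–C9 (steps 1–6)

Step 1
Reactants: 1 cis-2-phenyl-1,3-dioxan-5-ol (cis-1,3-O-benzylideneglycerol)
Product: 2 cis-5-(PMB-oxy)-2-phenyl-1,3-dioxane
Conditions: NaH, PMBCl, TBAI (cat.), DMF, 0 °C → rt
Reagents that add atoms: 4-methoxybenzyl chloride COc1ccc(CCl)cc1
Why: Williamson etherification of the only free hydroxyl of an achiral (mirror-symmetric) acetal, so no stereochemical issue arises.

Step 2
Reactants: 2 cis-5-(PMB-oxy)-2-phenyl-1,3-dioxane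
Product: 3 2-(PMB-oxy)propane-1,3-diol
Conditions: p-TsOH·H2O (cat.), MeOH, rt
Reagents that add atoms: none
Why: Acid-catalysed transacetalisation removes the benzylidene group as its dimethyl acetal, while the PMB ether survives catalytic acid at rt.

Step 3
Reactants: 3 2-(PMB-oxy)propane-1,3-diol
Product: 4 (S)-3-hydroxy-2-(PMB-oxy)propyl acetate
Conditions: lipase (Burkholderia cepacia lipase, Amano PS, immobilised), vinyl acetate (4 equiv), t-BuOMe, 25 °C, stopped at full conversion of 3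
Reagents that add atoms: vinyl acetate CC(=O)OC=C
Why: Lipase-catalysed enantiotopic-group-selective transesterification (desymmetrisation) of the prochiral diol with an irreversible acyl donor acetylates the pro‑S arm and sets the first stereocentre (C8) by asymmetric biocatalysis.

Step 4
Reactants: 4 (S)-3-hydroxy-2-(PMB-oxy)propyl acetate
Product: 5 (R)-2-(PMB-oxy)-3-(TES-oxy)propyl acetate
Conditions: TESCl, imidazole, CH2Cl2, 0 °C
Reagents that add atoms: chlorotriethylsilane CC[Si](Cl)(CC)CC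
Why: Silylation of the primary alcohol is fast at 0 °C and outruns 1,3-acyl migration, so the ee is kept (the descriptor changes by CIP priority only).

Step 5
Reactants: 5 (R)-2-(PMB-oxy)-3-(TES-oxy)propyl acetate
Product: 6 (R)-2-(PMB-oxy)-3-(TES-oxy)propan-1-ol
Conditions: DIBAL-H (2.2 equiv), CH2Cl2, −78 °C; Rochelle salt work-up
Reagents that add atoms: none
Why: Reductive ester cleavage under non-basic conditions removes the acetate without touching the TES ether or inducing silyl migration.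

Step 6
Reactants: 6 (R)-2-(PMB-oxy)-3-(TES-oxy)propan-1-ol
Product: 7 (S)-2-(PMB-oxy)-3-(TES-oxy)propanal
Conditions: Dess–Martin periodinane, NaHCO3, CH2Cl2, 0 °C → rt; used crude
Reagents that add atoms: none
Why: Buffered Dess–Martin oxidation gives the α-alkoxy aldehyde without epimerising C8.

### Fragment C1–C6/C10/C14/C15 (steps 7–14)

Step 7
Reactants: 8 3-methylbut-2-en-1-ol (prenol)
Product: 9 tert-butyldimethyl(3-methylbut-2-enyloxy)silane
Conditions: TBSCl, imidazole, CH2Cl2, rt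
Reagents that add atoms: tert-butyldimethylsilyl chloride CC(C)(C)[Si](C)(C)Cl
Why: Standard silylation of a primary allylic alcohol.

Step 8
Reactants: 9 tert-butyldimethyl(3-methylbut-2-enyloxy)silane
Product: 10 (E)-4-(TBS-oxy)-2-methylbut-2-en-1-ol
Conditions: SeO2 (0.5 equiv), t-BuOOH (3 equiv), salicylic acid (0.1 equiv), CH2Cl2, 0 °C → rt
Reagents that add atoms: tert-butyl hydroperoxide CC(C)(C)OO (terminal oxidant); selenium dioxide O=[Se]=O (catalytic oxygen-transfer agent)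
Why: Riley allylic oxidation (ene reaction then [2,3]-shift) oxidises only the methyl trans to the chain, fixing the E geometry of C4=C5.

Step 9
Reactants: 10 (E)-4-(TBS-oxy)-2-methylbut-2-en-1-ol
Product: 11 (E)-(4-bromo-3-methylbut-2-enyloxy)(tert-butyl)dimethylsilane
Conditions: CBr4, PPh3, CH2Cl2, 0 °C
Reagents that add atoms: carbon tetrabromide BrC(Br)(Br)Br
Why: Appel bromination is neutral and SN2, so the TBS ether and alkene geometry are kept.

Step 10
Reactants: 11 (E)-(4-bromo-3-methylbut-2-enyloxy)(tert-butyl)dimethylsilane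
Product: 12 (E)-6-(TBS-oxy)-4-methylhex-4-enenitrile
Conditions: MeCN (3.2 equiv), n-BuLi (3 equiv), THF, −78 °C; then 11, −78 → −40 °C
Reagents that add atoms: acetonitrile CC#N
Why: SN2 alkylation of lithioacetonitrile by the unhindered primary allylic bromide adds C1 and C2 without creating a stereocentre.

Step 11
Reactants: 12 (E)-6-(TBS-oxy)-4-methylhex-4-enenitrile
Product: 14 (E)-6-(TBS-oxy)-4-methylhex-4-enal, via N-diisobutylaluminio imine 13 (not isolated)
Conditions: DIBAL-H (1.2 equiv), toluene, −78 °C; then aqueous Rochelle salt, rt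
Reagents that add atoms: water O
Why: Partial DIBAL reduction of a nitrile stops at the aluminium imine, which hydrolyses to the aldehyde on work-up.

Step 12
Reactants: 14 (E)-6-(TBS-oxy)-4-methylhex-4-enal
Product: 15 methyl (2Z,6E)-8-(TBS-oxy)-2-iodo-6-methylocta-2,6-dienoate
Conditions: Ph3P=CHCO2Me (1.3 equiv), NIS (1.35 equiv), CH2Cl2, −20 °C, 15 min; then 14, K2CO3 (2 equiv), −20 °C → rt
Reagents that add atoms: methyl (triphenylphosphoranylidene)acetate COC(=O)C=P(c1ccccc1)(c1ccccc1)c1ccccc1; N-iodosuccinimide O=C1CCC(=O)N1I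
Why: Wittig olefination with the α-iodo stabilised ylide made in the flask puts the ester trans to the chain (Z-iodoenoate), which is the C2/C14-trans geometry needed at C1=C10.

Step 13
Reactants: 15 methyl (2Z,6E)-8-(TBS-oxy)-2-iodo-6-methylocta-2,6-dienoate
Product: 16 (2Z,6E)-8-(TBS-oxy)-2-iodo-6-methylocta-2,6-dien-1-ol
Conditions: DIBAL-H (2.5 equiv), CH2Cl2, −78 °C
Reagents that add atoms: none
Why: DIBAL 1,2-reduction of the enoate gives the allylic alcohol and leaves the vinyl iodide and its geometry intact at −78 °C.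

Step 14
Reactants: 16 (2Z,6E)-8-(TBS-oxy)-2-iodo-6-methylocta-2,6-dien-1-ol
Product: 17 (2Z,6E)-8-(TBS-oxy)-1-(TBDPS-oxy)-2-iodo-6-methylocta-2,6-diene
Conditions: TBDPSCl, imidazole, DMF, rt
Reagents that add atoms: tert-butyldiphenylsilyl chloride CC(C)(C)[Si](Cl)(c1ccccc1)c1ccccc1
Why: Silylation gives a C14 ether that outlasts the later selective removals of TES and primary TBS.

### Union and end game (steps 15–28)

Step 15
Reactants: 17 (2Z,6E)-8-(TBS-oxy)-1-(TBDPS-oxy)-2-iodo-6-methylocta-2,6-diene; 7 (S)-2-(PMB-oxy)-3-(TES-oxy)propanal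
Product: 20 (2S,3S,4Z,8E)-10-(TBS-oxy)-4-(TBDPS-oxymethyl)-2-(PMB-oxy)-8-methyl-1-(TES-oxy)deca-4,8-dien-3-ol, via vinyllithium 18 (not isolated), via vinylmagnesium bromide 19 (not isolated)
Conditions: 17 (1.3 equiv), t-BuLi (2.6 equiv), Et2O, −78 °C; MgBr2·OEt2 (3 equiv), −78 °C; then 7 in CH2Cl2, −78 → −40 °C
Reagents that add atoms: none
Why: Iodine–lithium exchange with retention of alkene geometry, transmetalation to magnesium and Cram-chelate-controlled addition (Mg bridging C=O and the α-OPMB, attack anti to the CH2OTES arm) give the 8,9-syn alcohol, i.e. 9S.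

Step 16
Reactants: 20 C9 alcohol
Product: 21 (2S,3S,4Z,8E)-3,10-bis(TBS-oxy)-4-(TBDPS-oxymethyl)-2-(PMB-oxy)-8-methyl-1-(TES-oxy)deca-4,8-diene
Conditions: TBSOTf, 2,6-lutidine, CH2Cl2, −78 → 0 °C
Reagents that add atoms: tert-butyldimethylsilyl triflate CC(C)(C)[Si](C)(C)OS(=O)(=O)C(F)(F)F
Why: Silyl triflate silylation protects the hindered allylic C9 alcohol as an ether that cannot β-eliminate in the later Baylis–Hillman step.

Step 17
Reactants: 21 fully protected chain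
Product: 22 (2S,3S,4Z,8E)-3,10-bis(TBS-oxy)-4-(TBDPS-oxymethyl)-2-(PMB-oxy)-8-methyldeca-4,8-dien-1-ol
Conditions: PPTS (0.2 equiv), MeOH/CH2Cl2 1:1, 0 °C
Reagents that add atoms: none
Why: Acid-catalysed methanolysis cleaves the primary TES ether about two orders of magnitude faster than the primary TBS ether, and the secondary TBS, TBDPS and PMB groups are untouched.

Step 18
Reactants: 22 C7 primary alcohol
Product: 23 (2R,3S,4Z,8E)-3,10-bis(TBS-oxy)-4-(TBDPS-oxymethyl)-2-(PMB-oxy)-8-methyldeca-4,8-dienal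
Conditions: Dess–Martin periodinane, NaHCO3, CH2Cl2, 0 °C → rt; used crude
Reagents that add atoms: none
Why: Buffered Dess–Martin oxidation gives the C7 aldehyde without epimerising C8 (the descriptor changes by CIP priority only).

Step 19
Reactants: 23 C7 aldehyde
Product: 24 methyl (3RS,4S,5S,6Z,10E)-5,12-bis(TBS-oxy)-6-(TBDPS-oxymethyl)-3-hydroxy-4-(PMB-oxy)-10-methyl-2-methylidenedodeca-6,10-dienoate
Conditions: methyl acrylate (10 equiv), DABCO (1.0 equiv), MeOH (2 equiv), rt, 2–4 d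
Reagents that add atoms: methyl acrylate C=CC(=O)OC
Why: Morita–Baylis–Hillman reaction of the activated α-alkoxy aldehyde adds C11–C13; the new C7 carbinol forms as an epimer mixture that does not matter because it is erased in step 20.

Step 20
Reactants: 24 Baylis–Hillman adduct
Product: 25 methyl (2Z,4S,5S,6Z,10E)-2-(bromomethyl)-5,12-bis(TBS-oxy)-6-(TBDPS-oxymethyl)-4-(PMB-oxy)-10-methyldodeca-2,6,10-trienoate
Conditions: NBS (1.5 equiv) premixed with Me2S (1.8 equiv), CH2Cl2, 0 °C; then 24, 0 °C → rt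
Reagents that add atoms: N-bromosuccinimide O=C1CCC(=O)N1Br
Why: Corey–Kim-type activation of the alcohol and SN2′ attack of bromide give the thermodynamically favoured (Z)-2-(bromomethyl)enoate, converging both C7 epimers; the premixed sulfonium salt does not brominate the other alkenes.

Step 21
Reactants: 25 allylic bromide
Product: 26 methyl (2Z,4S,5S,6Z,10E)-2-(bromomethyl)-5-(TBS-oxy)-6-(TBDPS-oxymethyl)-12-hydroxy-4-(PMB-oxy)-10-methyldodeca-2,6,10-trienoate
Conditions: CSA (0.2 equiv), MeOH/CH2Cl2 1:1, 0 °C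
Reagents that add atoms: none
Why: Acid-catalysed methanolysis removes the primary allylic TBS ether selectively over the hindered secondary TBS and the TBDPS ether, and amine-free acid conditions spare the allylic bromide.

Step 22
Reactants: 26 C6 allylic alcohol
Product: 27 methyl (2Z,4S,5S,6Z,10E)-2-(bromomethyl)-5-(TBS-oxy)-6-(TBDPS-oxymethyl)-4-(PMB-oxy)-10-methyl-12-oxododeca-2,6,10-trienoate
Conditions: MnO2 (20 equiv), CH2Cl2, rt
Reagents that add atoms: none
Why: Heterogeneous MnO2 oxidation of the allylic alcohol is neutral, keeps the E-enal geometry and tolerates the allylic bromide.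

Step 23
Reactants: 27 bromo-enoate enal
Product: 30 (6R,7S,8S,9S)-8-(PMB-oxy)-9-(TBS-oxy)-14-(TBDPS-oxy)germacra-1(10),4,11(13)-trien-12,6-olide, via allylchromium(III) species 28 (not isolated), via hydroxy ester 29 (not isolated)
Conditions: CrCl2 (8 equiv), THF, rt, 27 added by syringe pump over 10 h (final 2 mM); aq. NH4Cl work-up; then PPTS (0.2 equiv), toluene, 40 °C
Reagents that add atoms: none
Why: Intramolecular Nozaki–Hiyama-type Cr(II) Barbier allylation through the γ-carbon (C7) in a chair transition state with both ring chains equatorial (H6/H7 anti) gives the 6,7-trans relationship, while allylic 1,3-strain holds H8 in the plane of C7=C11 so the aldehyde attacks anti to the C8–C9 bond (7S, hence 6R); the hydroxy ester then lactonises to the trans-fused γ-lactone.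

Step 24
Reactants: 30 macrocyclic lactone
Product: 31 (6R,7R,8S,9S)-8-hydroxy-9-(TBS-oxy)-14-(TBDPS-oxy)germacra-1(10),4,11(13)-trien-12,6-olide
Conditions: DDQ (1.5 equiv), CH2Cl2/pH 7 buffer 10:1, 0 °C → rt
Reagents that add atoms: none
Why: Oxidative PMB cleavage by DDQ is neutral and leaves silyl ethers, the isolated alkenes and the α-methylene lactone untouched.

Step 25
Reactants: 31 C8 alcohol
Product: 32 (6R,7S,8S,9S)-8-(methacryloyloxy)-9-(TBS-oxy)-14-(TBDPS-oxy)germacra-1(10),4,11(13)-trien-12,6-olide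
Conditions: methacrylic anhydride (3 equiv), Et3N (4 equiv), DMAP (0.3 equiv), CH2Cl2, 0 °C → rt
Reagents that add atoms: methacrylic anhydride C=C(C)C(=O)OC(=O)C(C)=C
Why: DMAP-catalysed acylation installs the C8 ester while O9 is still silylated, so no acyl migration between O8 and O9 can occur.

Step 26
Reactants: 32 C8 methacrylate
Product: 33 (6R,7S,8S,9S)-9,14-dihydroxy-8-(methacryloyloxy)germacra-1(10),4,11(13)-trien-12,6-olide
Conditions: HF·pyridine (excess), pyridine, THF, 0 °C → rt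
Reagents that add atoms: none
Why: Buffered fluoride desilylation removes both silyl ethers under weakly acidic conditions that neither cleave nor migrate the esters.

Step 27
Reactants: 33 C9/C14 diol
Product: 34 (6R,7S,8S,9S)-9-hydroxy-8-(methacryloyloxy)-14-oxogermacra-1(10),4,11(13)-trien-12,6-olide
Conditions: TEMPO (0.2 equiv), PhI(OAc)2 (1.2 equiv), CH2Cl2, rt
Reagents that add atoms: none
Why: TEMPO/PhI(OAc)2 oxidation is selective for the primary allylic alcohol over the hindered secondary one and gives the enal without alkene isomerisation.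

Step 28
Reactants: 34 C9 alcohol enal
Product: 35 target, (6R,7S,8S,9S)-9-acetoxy-8-(methacryloyloxy)-14-oxogermacra-1(10),4,11(13)-trien-12,6-olide
Conditions: Ac2O (3 equiv), pyridine, DMAP (0.1 equiv), CH2Cl2, 0 °C
Reagents that add atoms: acetic anhydride CC(=O)OC(C)=O
Why: Fast DMAP-catalysed acetylation of the free C9 alcohol outruns any migration of the C8 methacrylate and completes the target.

## Compound list

1 | cis-2-phenyl-1,3-dioxan-5-ol (cis-1,3-O-benzylideneglycerol) | O[C@H]1CO[C@@H](c2ccccc2)OC1 | starting material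
2 | cis-5-(PMB-oxy)-2-phenyl-1,3-dioxane | COc1ccc(CO[C@H]2CO[C@@H](c3ccccc3)OC2)cc1 | intermediate
3 | 2-(PMB-oxy)propane-1,3-diol | COc1ccc(COC(CO)CO)cc1 | intermediate
4 | (S)-3-hydroxy-2-(PMB-oxy)propyl acetate | CC(=O)OC[C@H](CO)OCc1ccc(OC)cc1 | intermediate
5 | (R)-2-(PMB-oxy)-3-(TES-oxy)propyl acetate | CC(=O)OC[C@H](CO[Si](CC)(CC)CC)OCc1ccc(OC)cc1 | intermediate
6 | (R)-2-(PMB-oxy)-3-(TES-oxy)propan-1-ol | OC[C@H](CO[Si](CC)(CC)CC)OCc1ccc(OC)cc1 | intermediate
7 | (S)-2-(PMB-oxy)-3-(TES-oxy)propanal | O=C[C@H](CO[Si](CC)(CC)CC)OCc1ccc(OC)cc1 | intermediate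
8 | 3-methylbut-2-en-1-ol (prenol) | CC(C)=CCO | starting material
9 | tert-butyldimethyl(3-methylbut-2-enyloxy)silane | CC(C)=CCO[Si](C)(C)C(C)(C)C | intermediate
10 | (E)-4-(TBS-oxy)-2-methylbut-2-en-1-ol | CC(C)(C)[Si](C)(C)OC/C=C(\C)CO | intermediate
11 | (E)-(4-bromo-3-methylbut-2-enyloxy)(tert-butyl)dimethylsilane | CC(C)(C)[Si](C)(C)OC/C=C(\C)CBr | intermediate
12 | (E)-6-(TBS-oxy)-4-methylhex-4-enenitrile | CC(C)(C)[Si](C)(C)OC/C=C(\C)CCC#N | intermediate
13 | N-(diisobutylaluminio)imine of aldehyde 14 | CC(C)C[Al](CC(C)C)N=CCC/C(C)=C/CO[Si](C)(C)C(C)(C)C | intermediate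
14 | (E)-6-(TBS-oxy)-4-methylhex-4-enal | CC(C)(C)[Si](C)(C)OC/C=C(\C)CCC=O | intermediate
15 | methyl (2Z,6E)-8-(TBS-oxy)-2-iodo-6-methylocta-2,6-dienoate | COC(=O)/C(I)=C/CC/C(C)=C/CO[Si](C)(C)C(C)(C)C | intermediate
16 | (2Z,6E)-8-(TBS-oxy)-2-iodo-6-methylocta-2,6-dien-1-ol | OC/C(I)=C/CC/C(C)=C/CO[Si](C)(C)C(C)(C)C | intermediate
17 | (2Z,6E)-8-(TBS-oxy)-1-(TBDPS-oxy)-2-iodo-6-methylocta-2,6-diene | CC(C)(C)[Si](OC/C(I)=C/CC/C(C)=C/CO[Si](C)(C)C(C)(C)C)(c1ccccc1)c1ccccc1 | intermediate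
18 | vinyllithium from 17 (Li in place of I, geometry retained) | CC(C)(C)[Si](OC/C([Li])=C/CC/C(C)=C/CO[Si](C)(C)C(C)(C)C)(c1ccccc1)c1ccccc1 | intermediate
19 | vinylmagnesium bromide from 18 (geometry retained) | CC(C)(C)[Si](OC/C([Mg]Br)=C/CC/C(C)=C/CO[Si](C)(C)C(C)(C)C)(c1ccccc1)c1ccccc1 | intermediate
20 | (2S,3S,4Z,8E)-10-(TBS-oxy)-4-(TBDPS-oxymethyl)-2-(PMB-oxy)-8-methyl-1-(TES-oxy)deca-4,8-dien-3-ol (8S,9S in target numbering) | CC[Si](CC)(CC)OC[C@H](OCc1ccc(OC)cc1)[C@@H](O)/C(CO[Si](c1ccccc1)(c1ccccc1)C(C)(C)C)=C\CC/C(C)=C/CO[Si](C)(C)C(C)(C)C | intermediate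
21 | (2S,3S,4Z,8E)-3,10-bis(TBS-oxy)-4-(TBDPS-oxymethyl)-2-(PMB-oxy)-8-methyl-1-(TES-oxy)deca-4,8-diene | CC[Si](CC)(CC)OC[C@H](OCc1ccc(OC)cc1)[C@@H](O[Si](C)(C)C(C)(C)C)/C(CO[Si](c1ccccc1)(c1ccccc1)C(C)(C)C)=C\CC/C(C)=C/CO[Si](C)(C)C(C)(C)C | intermediate
22 | (2S,3S,4Z,8E)-3,10-bis(TBS-oxy)-4-(TBDPS-oxymethyl)-2-(PMB-oxy)-8-methyldeca-4,8-dien-1-ol | OC[C@H](OCc1ccc(OC)cc1)[C@@H](O[Si](C)(C)C(C)(C)C)/C(CO[Si](c1ccccc1)(c1ccccc1)C(C)(C)C)=C\CC/C(C)=C/CO[Si](C)(C)C(C)(C)C | intermediate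
23 | (2R,3S,4Z,8E)-3,10-bis(TBS-oxy)-4-(TBDPS-oxymethyl)-2-(PMB-oxy)-8-methyldeca-4,8-dienal | O=C[C@H](OCc1ccc(OC)cc1)[C@@H](O[Si](C)(C)C(C)(C)C)/C(CO[Si](c1ccccc1)(c1ccccc1)C(C)(C)C)=C\CC/C(C)=C/CO[Si](C)(C)C(C)(C)C | intermediate
24 | methyl (3RS,4S,5S,6Z,10E)-5,12-bis(TBS-oxy)-6-(TBDPS-oxymethyl)-3-hydroxy-4-(PMB-oxy)-10-methyl-2-methylidenedodeca-6,10-dienoate (C3 epimer mixture) | C=C(C(=O)OC)C(O)[C@H](OCc1ccc(OC)cc1)[C@@H](O[Si](C)(C)C(C)(C)C)/C(CO[Si](c1ccccc1)(c1ccccc1)C(C)(C)C)=C\CC/C(C)=C/CO[Si](C)(C)C(C)(C)C | intermediate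
25 | methyl (2Z,4S,5S,6Z,10E)-2-(bromomethyl)-5,12-bis(TBS-oxy)-6-(TBDPS-oxymethyl)-4-(PMB-oxy)-10-methyldodeca-2,6,10-trienoate | COC(=O)/C(CBr)=C/[C@H](OCc1ccc(OC)cc1)[C@@H](O[Si](C)(C)C(C)(C)C)/C(CO[Si](c1ccccc1)(c1ccccc1)C(C)(C)C)=C\CC/C(C)=C/CO[Si](C)(C)C(C)(C)C | intermediate
26 | methyl (2Z,4S,5S,6Z,10E)-2-(bromomethyl)-5-(TBS-oxy)-6-(TBDPS-oxymethyl)-12-hydroxy-4-(PMB-oxy)-10-methyldodeca-2,6,10-trienoate | COC(=O)/C(CBr)=C/[C@H](OCc1ccc(OC)cc1)[C@@H](O[Si](C)(C)C(C)(C)C)/C(CO[Si](c1ccccc1)(c1ccccc1)C(C)(C)C)=C\CC/C(C)=C/CO | intermediate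
27 | methyl (2Z,4S,5S,6Z,10E)-2-(bromomethyl)-5-(TBS-oxy)-6-(TBDPS-oxymethyl)-4-(PMB-oxy)-10-methyl-12-oxododeca-2,6,10-trienoate | COC(=O)/C(CBr)=C/[C@H](OCc1ccc(OC)cc1)[C@@H](O[Si](C)(C)C(C)(C)C)/C(CO[Si](c1ccccc1)(c1ccccc1)C(C)(C)C)=C\CC/C(C)=C/C=O | intermediate
28 | allylchromium(III) species from 27 (CrCl2 in place of Br, allyl geometry equilibrating) | COC(=O)C(C[Cr](Cl)Cl)=C[C@H](OCc1ccc(OC)cc1)[C@@H](O[Si](C)(C)C(C)(C)C)/C(CO[Si](c1ccccc1)(c1ccccc1)C(C)(C)C)=C\CC/C(C)=C/C=O | intermediate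
29 | methyl (6R,7S,8S,9S)-6-hydroxy-8-(PMB-oxy)-9-(TBS-oxy)-14-(TBDPS-oxy)germacra-1(10),4,11(13)-trien-12-oate (4E; C2/C9 cis at C1=C10) | COc1ccc(cc1)CO[C@H]2[C@@H](C(=C)C(=O)OC)[C@H](O)/C=C(\C)CC/C=C(/CO[Si](c3ccccc3)(c3ccccc3)C(C)(C)C)[C@@H]2O[Si](C)(C)C(C)(C)C | intermediate
30 | (6R,7S,8S,9S)-8-(PMB-oxy)-9-(TBS-oxy)-14-(TBDPS-oxy)germacra-1(10),4,11(13)-trien-12,6-olide | COc1ccc(cc1)CO[C@H]2[C@H]3C(=C)C(=O)O[C@@H]3/C=C(\C)CC/C=C(/CO[Si](c4ccccc4)(c4ccccc4)C(C)(C)C)[C@@H]2O[Si](C)(C)C(C)(C)C | intermediate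
31 | (6R,7R,8S,9S)-8-hydroxy-9-(TBS-oxy)-14-(TBDPS-oxy)germacra-1(10),4,11(13)-trien-12,6-olide | O[C@H]1[C@H]2C(=C)C(=O)O[C@@H]2/C=C(\C)CC/C=C(/CO[Si](c3ccccc3)(c3ccccc3)C(C)(C)C)[C@@H]1O[Si](C)(C)C(C)(C)C | intermediate
32 | (6R,7S,8S,9S)-8-(methacryloyloxy)-9-(TBS-oxy)-14-(TBDPS-oxy)germacra-1(10),4,11(13)-trien-12,6-olide | C=C(C)C(=O)O[C@H]1[C@H]2C(=C)C(=O)O[C@@H]2/C=C(\C)CC/C=C(/CO[Si](c3ccccc3)(c3ccccc3)C(C)(C)C)[C@@H]1O[Si](C)(C)C(C)(C)C | intermediate
33 | (6R,7S,8S,9S)-9,14-dihydroxy-8-(methacryloyloxy)germacra-1(10),4,11(13)-trien-12,6-olide | C=C(C)C(=O)O[C@H]1[C@H]2C(=C)C(=O)O[C@@H]2/C=C(\C)CC/C=C(/CO)[C@@H]1O | intermediate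
34 | (6R,7S,8S,9S)-9-hydroxy-8-(methacryloyloxy)-14-oxogermacra-1(10),4,11(13)-trien-12,6-olide | C=C(C)C(=O)O[C@H]1[C@H]2C(=C)C(=O)O[C@@H]2/C=C(\C)CC/C=C(/C=O)[C@@H]1O | intermediate
35 | (6R,7S,8S,9S)-9-acetoxy-8-(methacryloyloxy)-14-oxogermacra-1(10),4,11(13)-trien-12,6-olide (4E; formyl trans to C2 at C1=C10) | C=C(C)C(=O)O[C@H]1[C@H]2C(=C)C(=O)O[C@@H]2/C=C(\C)CC/C=C(/C=O)[C@@H]1OC(C)=O | target

## Step count and risk

Total step count: 28.
Longest linear sequence: 22 steps (prenol 8 through steps 7–28 to 35); the glycerol branch is 6 steps to the union.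

Three steps most likely to fail:

Step 23 (Cr-mediated macrocyclisation). This is the weakest point of the route: the 6,7-trans outcome and the C7 face are predicted from transition-state models, not guaranteed, and oligomerisation or loss of the labile bromide can cut the yield. The fallback sets out from 24 and comes back at 30. Acetylation of 24 (Ac2O, pyridine, DMAP) gives the Baylis–Hillman acetate F1. CSA in MeOH frees the C6 alcohol F2, and MnO2 gives the enal acetate F3, so no allylic bromide is carried through deprotection and oxidation. Ring closure is then a Pd(0)-catalysed umpolung allylation (Pd(PPh3)4 10 mol %, Et2Zn 3 equiv, THF, 2 mM, rt): ionisation of the acetate to a π-allylpalladium complex and transmetalation give the allylzinc species F4, which adds to the enal through a chair transition state to give 29 and, after PPTS, 30. This changes the precursor and the metal manifold, not the bond formed, so it addresses yield more than facial selectivity.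

Step 15 (chelation-controlled union). The risks are decomposition of the vinyllithium and a low syn/anti ratio at C9. The fallback sets out from 17 and 7 and comes back at 20. A Nozaki–Hiyama–Kishi coupling (CrCl2, NiCl2 1 mol %, DMF/THF, rt) through the alkenylchromium(III) species F5 needs no organolithium and gives 20 together with its (9R)-epimer F6. The mixture is oxidised (Dess–Martin) to the C9 enone F7. Reagent-controlled Corey–Bakshi–Shibata reduction ((S)-Me-CBS, catecholborane, toluene, −78 °C; the 2-substituted alkenyl group acts as the large group, matched with the Felkin preference) returns 20 as the 9S alcohol.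

Step 19 (Baylis–Hillman reaction). The hindered α-alkoxy aldehyde may react slowly, and long exposure to DABCO can epimerise C8. The fallback sets out from 23 and comes back at 24. Hydroalumination of methyl propiolate (DIBAL-H, NMO, THF, 0 °C) gives [1-(methoxycarbonyl)vinyl]diisobutylaluminium F8, a preformed α-acrylate anion equivalent. It adds to 23 at −78 → 0 °C within hours in an aldol-type reaction without amine base and gives 24 directly.

## Further compounds

F1 | step 23 | Baylis–Hillman acetate: methyl (3RS,4S,5S,6Z,10E)-3-acetoxy-5,12-bis(TBS-oxy)-6-(TBDPS-oxymethyl)-4-(PMB-oxy)-10-methyl-2-methylidenedodeca-6,10-dienoate | C=C(C(=O)OC)C(OC(C)=O)[C@H](OCc1ccc(OC)cc1)[C@@H](O[Si](C)(C)C(C)(C)C)/C(CO[Si](c1ccccc1)(c1ccccc1)C(C)(C)C)=C\CC/C(C)=C/CO[Si](C)(C)C(C)(C)C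
F2 | step 23 | C6 alcohol: 12-hydroxy analogue of F1 (primary TBS removed) | C=C(C(=O)OC)C(OC(C)=O)[C@H](OCc1ccc(OC)cc1)[C@@H](O[Si](C)(C)C(C)(C)C)/C(CO[Si](c1ccccc1)(c1ccccc1)C(C)(C)C)=C\CC/C(C)=C/CO
F3 | step 23 | enal acetate: 12-oxo analogue of F1 | C=C(C(=O)OC)C(OC(C)=O)[C@H](OCc1ccc(OC)cc1)[C@@H](O[Si](C)(C)C(C)(C)C)/C(CO[Si](c1ccccc1)(c1ccccc1)C(C)(C)C)=C\CC/C(C)=C/C=O
F4 | step 23 | allylzinc species from F3 (EtZn on C13, allyl geometry equilibrating) | CC[Zn]CC(C(=O)OC)=C[C@H](OCc1ccc(OC)cc1)[C@@H](O[Si](C)(C)C(C)(C)C)/C(CO[Si](c1ccccc1)(c1ccccc1)C(C)(C)C)=C\CC/C(C)=C/C=O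
F5 | step 15 | alkenylchromium(III) species from 17 (CrCl2 in place of I, geometry retained) | CC(C)(C)[Si](OC/C([Cr](Cl)Cl)=C/CC/C(C)=C/CO[Si](C)(C)C(C)(C)C)(c1ccccc1)c1ccccc1
F6 | step 15 | (9R)-epimer of 20: (2S,3R,4Z,8E)-10-(TBS-oxy)-4-(TBDPS-oxymethyl)-2-(PMB-oxy)-8-methyl-1-(TES-oxy)deca-4,8-dien-3-ol | CC[Si](CC)(CC)OC[C@H](OCc1ccc(OC)cc1)[C@H](O)/C(CO[Si](c1ccccc1)(c1ccccc1)C(C)(C)C)=C\CC/C(C)=C/CO[Si](C)(C)C(C)(C)C
F7 | step 15 | C9 enone: (2S,4Z,8E)-10-(TBS-oxy)-4-(TBDPS-oxymethyl)-2-(PMB-oxy)-8-methyl-1-(TES-oxy)deca-4,8-dien-3-one | CC[Si](CC)(CC)OC[C@H](OCc1ccc(OC)cc1)C(=O)/C(CO[Si](c1ccccc1)(c1ccccc1)C(C)(C)C)=C\CC/C(C)=C/CO[Si](C)(C)C(C)(C)C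
F8 | step 19 | [1-(methoxycarbonyl)vinyl]diisobutylaluminium | C=C(C(=O)OC)[Al](CC(C)C)CC(C)C
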